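## Retrosynthetic overview

1. Backbone numbering C1–C19 is used throughout (pentyl = C1–C5; oxolane carbons = C6 (pentyl), C7 (acyloxy), C8, C9; carbinol = C10; vinyl = C18=C19). The target is unmasked from a C10-silylated oxolan-7-ol by myristoylation at O7 and desilylation.
2. Key disconnection: the ring bond between the oxygen on C9 and C6. The enabling feature is that the ring oxygen and the C7 oxygen are vicinal, with pentyl and acyloxy cis, which is the outcome of anti addition of two oxygens across a (Z)-C6=C7 alkene. The ring oxygen also sits on C9, homoallylic to that alkene and 1,3-syn to O7, so the retron is a hydroxyl-directed epoxidation followed by strain-releasing opening of the oxirane at C6.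
3. The acyclic (Z)-homoallylic alcohol is traced to a homopropargylic alcohol (semi-hydrogenation), and this to a terminal epoxide plus hept-1-yne (C7–C8 bond).
4. The epoxide is traced to C2-symmetric (R,R)-diepoxybutane plus an oct-7-enyl Grignard reagent (C11–C12 bond). C9 and C10 are bought, and the order of the two epoxide openings distinguishes O10 (silylated) from O9 (free).
5. Ring order: the oxolane, the only ring of the target, is closed in the key step; the oxirane that drives it is made and consumed in the same flask.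

Key step: step 5

Remark: (2R,2'R)-2,2'-bioxirane, the D-threitol-derived enantiomer of 1,2:3,4-diepoxybutane, is taken as a purchasable building block.

## Route

Step 1
Reactants: 1 8-bromooct-1-ene; 2 (2R,2'R)-2,2'-bioxirane
Product: 4 (1R)-1-[(2R)-oxiran-2-yl]dec-9-en-1-ol, via oct-7-enylmagnesium bromide 3 (not isolated)
Conditions: 1, Mg, THF, rt; then slow addition to 2 (excess), CuI (cat.), THF, −30 °C; H2O quench
Reagents that add atoms: none
Why: Copper-catalysed Grignard opening of an epoxide (SN2 at the unsubstituted terminal carbon) should add the octenyl chain to one oxirane of C2-symmetric 2, whose two rings are equivalent so that only over-addition (suppressed by excess 2 and inverse addition) has to be avoided; both stereocentres (C9, C10) are carried over unchanged from 2.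

Step 2
Reactants: 4 (1R)-1-[(2R)-oxiran-2-yl]dec-9-en-1-ol
Product: 5 tert-butyl(dimethyl){[(1R)-1-[(2R)-oxiran-2-yl]dec-9-en-1-yl]oxy}silane
Conditions: TBSCl, imidazole, DMAP (cat.), DMF, 0 °C to rt
Reagents that add atoms: tert-butyldimethylsilyl chloride, CC(C)(C)[Si](C)(C)Cl
Why: Imidazole-promoted silyl ether formation on the secondary alcohol proceeds without a free alkoxide, which avoids Payne rearrangement of the adjacent oxirane and fixes O10 as the unreactive oxygen for the key step; no stereocentre is touched.

Step 3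
Reactants: 5 tert-butyl(dimethyl){[(1R)-1-[(2R)-oxiran-2-yl]dec-9-en-1-yl]oxy}silane; 6 hept-1-yne
Product: 8 (9R,10R)-10-{[tert-butyl(dimethyl)silyl]oxy}nonadec-18-en-6-yn-9-ol, via hept-1-ynyllithium 7 (not isolated)
Conditions: 6, n-BuLi, THF, −78 °C; BF3·OEt2; then 5, −78 °C; H2O quench
Reagents that add atoms: none
Why: In this Yamaguchi–Hirao alkynylation the lithium acetylide opens the BF3-activated terminal oxirane at its CH2 carbon (C8) at low temperature, where the new alkoxide is held as a borate so that 1,2-silyl migration is suppressed, and the C9 hydroxyl is released with its configuration retained.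

Step 4
Reactants: 8 (9R,10R)-10-{[tert-butyl(dimethyl)silyl]oxy}nonadec-18-en-6-yn-9-ol
Product: 9 (6Z,9R,10R)-10-{[tert-butyl(dimethyl)silyl]oxy}nonadeca-6,18-dien-9-ol
Conditions: H2 (1 atm), Pd/CaCO3 poisoned with Pb(OAc)2 (Lindlar catalyst), quinoline, hexane/EtOAc, rt, stopped after one equivalent of H2
Reagents that add atoms: none
Why: Lindlar semi-hydrogenation delivers H2 syn on the poisoned Pd surface to give the Z-alkene, and the internal alkyne, which binds far more strongly than the remote monosubstituted alkene, should be consumed first.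

Step 5
Reactants: 9 (6Z,9R,10R)-10-{[tert-butyl(dimethyl)silyl]oxy}nonadeca-6,18-dien-9-ol
Product: 11 (2S,3S,5R)-5-[(1R)-1-{[tert-butyl(dimethyl)silyl]oxy}dec-9-en-1-yl]-2-pentyloxolan-3-ol, via syn-epoxy alcohol 10 (not isolated)
Conditions: VO(acac)2 (cat.), t-BuOOH (anhydrous, decane), CH2Cl2, 0 °C to rt; then CSA (cat.), rt, same flask
Reagents that add atoms: tert-butyl hydroperoxide, CC(C)(C)OO
Why: VO(acac)2 is oxidised by t-BuOOH to a pentavalent vanadium alkylperoxo species that binds the C9 hydroxyl as a vanadate ester and transfers oxygen intramolecularly to the homoallylic Z-alkene (hydroxyl-directed epoxidation), giving syn-epoxy alcohol 10, whose C9 hydroxyl then opens the acid-activated oxirane at C6 by SN2 to form the O–C6 bond. The closest known reaction type is the one-flask vanadium-directed epoxidation and acid-catalysed cyclisation of (Z)-homoallylic alcohols to 2,3-cis-2,5-trans-3-hydroxyoxolanes. The oxolane is closed by a 5-endo epoxide opening (attack at the distal oxirane carbon), driven by release of oxirane strain and preferred over 4-exo attack at C7 because that would give an oxetane. C7 is set by the facial selectivity of oxygen transfer: in the chair-like vanadate transition state the C10 substituent is equatorial and A(1,3) strain of the Z-olefin fixes the allylic conformation, so oxygen is delivered to the face that gives the (6R,7S)-epoxide 1,3-syn to O9. C6 is set by stereospecific inversion in the anti opening of the cis-epoxide, which translates the Z geometry into the 2,3-cis (pentyl/hydroxyl) and, together with the syn relationship, the 2,5-trans arrangement, i.e. 6S,7S,9R. The step needs chemoselectivity for C6=C7 over the terminal alkene, secured because only the homoallylic alkene is within reach of the vanadium-bound peroxide, and selectivity for O9 over O10, secured because O10 is a bulky silyl ether that cannot make the otherwise faster 5-exo closure onto C7, so the only hydroxyl set free is the C7–OH that must carry the myristate.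

Step 6
Reactants: 11 (2S,3S,5R)-5-[(1R)-1-{[tert-butyl(dimethyl)silyl]oxy}dec-9-en-1-yl]-2-pentyloxolan-3-ol; 12 tetradecanoyl chloride
Product: 13 (2S,3S,5R)-5-[(1R)-1-{[tert-butyl(dimethyl)silyl]oxy}dec-9-en-1-yl]-2-pentyloxolan-3-yl tetradecanoate
Conditions: pyridine, DMAP (cat.), CH2Cl2, 0 °C to rt
Reagents that add atoms: none
Why: DMAP-catalysed acylation (nucleophilic catalysis through the acylpyridinium ion) of the only free hydroxyl, the ring C7–OH, should install the tetradecanoate with retention, since the C–O bond is not broken.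

Step 7
Reactants: 13 (2S,3S,5R)-5-[(1R)-1-{[tert-butyl(dimethyl)silyl]oxy}dec-9-en-1-yl]-2-pentyloxolan-3-yl tetradecanoate
Product: 14 (2S,3S,5R)-5-[(1R)-1-hydroxydec-9-en-1-yl]-2-pentyloxolan-3-yl tetradecanoate
Conditions: HF·pyridine, THF/pyridine, 0 °C to rt
Reagents that add atoms: none
Why: Fluoride-driven desilylation (formation of the strong Si–F bond) under buffered, non-basic conditions should free the C10 hydroxyl without ester cleavage or acyl migration, the ester and carbinol oxygens being 1,4-related and trans across the ring.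

## Compound list

1 | 8-bromooct-1-ene | C=CCCCCCCBr | starting material
2 | (2R,2'R)-2,2'-bioxirane [(R,R)-1,2:3,4-diepoxybutane] | C1O[C@H]1[C@H]1CO1 | starting material
3 | oct-7-enylmagnesium bromide | C=CCCCCCC[Mg]Br | intermediate
4 | (1R)-1-[(2R)-oxiran-2-yl]dec-9-en-1-ol | C=CCCCCCCC[C@@H](O)[C@H]1CO1 | intermediate
5 | tert-butyl(dimethyl){[(1R)-1-[(2R)-oxiran-2-yl]dec-9-en-1-yl]oxy}silane | C=CCCCCCCC[C@@H](O[Si](C)(C)C(C)(C)C)[C@H]1CO1 | intermediate
6 | hept-1-yne | C#CCCCCC | starting material
7 | hept-1-ynyllithium | [Li]C#CCCCCC | intermediate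
8 | (9R,10R)-10-{[tert-butyl(dimethyl)silyl]oxy}nonadec-18-en-6-yn-9-ol | C=CCCCCCCC[C@@H](O[Si](C)(C)C(C)(C)C)[C@H](O)CC#CCCCCC | intermediate
9 | (6Z,9R,10R)-10-{[tert-butyl(dimethyl)silyl]oxy}nonadeca-6,18-dien-9-ol | C=CCCCCCCC[C@@H](O[Si](C)(C)C(C)(C)C)[C@H](O)C/C=C\CCCCC | intermediate
10 | (2R,3R)-3-{[tert-butyl(dimethyl)silyl]oxy}-1-[(2S,3R)-3-pentyloxiran-2-yl]dodec-11-en-2-ol (syn-epoxy alcohol; 6R,7S,9R,10R in backbone numbering) | C=CCCCCCCC[C@@H](O[Si](C)(C)C(C)(C)C)[C@H](O)C[C@@H]1O[C@@H]1CCCCC | intermediate
11 | (2S,3S,5R)-5-[(1R)-1-{[tert-butyl(dimethyl)silyl]oxy}dec-9-en-1-yl]-2-pentyloxolan-3-ol | C=CCCCCCCC[C@@H](O[Si](C)(C)C(C)(C)C)[C@H]1C[C@H](O)[C@H](CCCCC)O1 | intermediate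
12 | tetradecanoyl chloride | CCCCCCCCCCCCCC(=O)Cl | starting material
13 | (2S,3S,5R)-5-[(1R)-1-{[tert-butyl(dimethyl)silyl]oxy}dec-9-en-1-yl]-2-pentyloxolan-3-yl tetradecanoate | C=CCCCCCCC[C@@H](O[Si](C)(C)C(C)(C)C)[C@H]1C[C@H](OC(=O)CCCCCCCCCCCCC)[C@H](CCCCC)O1 | intermediate
14 | (2S,3S,5R)-5-[(1R)-1-hydroxydec-9-en-1-yl]-2-pentyloxolan-3-yl tetradecanoate | C=CCCCCCCC[C@@H](O)[C@H]1C[C@H](OC(=O)CCCCCCCCCCCCC)[C@H](CCCCC)O1 | target

## Step count and risks

Total step count: 7. Longest linear sequence: 7 steps (1/2 → 4 → 5 → 8 → 9 → 11 → 13 → 14).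

Steps most likely to fail:

**Step 5 (key step).** What may go wrong: erosion of facial control in the directed oxygen transfer, oxidation of the carbinol instead of the alkene, or diversion of the oxirane opening by participation of the silyloxy oxygen. The fallback sets out from 9 and returns at 10, then 11; it replaces the metal-bound oxidant by a substrate-controlled electrophilic cyclisation. The C9 hydroxyl of 9 would be converted (Boc2O, DMAP, MeCN) into tert-butyl (6Z,9R,10R)-10-{[tert-butyl(dimethyl)silyl]oxy}nonadeca-6,18-dien-9-yl carbonate F1. Iodocarbonate cyclisation (I2, MeCN, −20 °C; iodine adds only reversibly to the terminal alkene) should give (4R,6S)-4-[(1R)-1-{[tert-butyl(dimethyl)silyl]oxy}dec-9-en-1-yl]-6-[(1S)-1-iodohexyl]-1,3-dioxan-2-one F2. Its 1,3-syn relationship is set by a chair-like six-membered transition state with both substituents equatorial, and oxygen and iodine add anti across the Z-alkene. K2CO3 in MeOH then cleaves the carbonate and closes the C7 alkoxide onto the iodide with inversion, giving the same syn cis-epoxy alcohol 10, now isolated. CSA (cat.) in CH2Cl2 completes the 5-endo closure to 11.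

**Step 4.** What may go wrong: hydrogenation or isomerisation of the terminal alkene, or over-reduction of the new Z-alkene, on the palladium surface. The fallback sets out from 5 and returns at 9, bypassing 8 and any hydrogenation. Pentylmagnesium bromide (2 equiv) and CuBr·SMe2 (Et2O, −40 °C) give bromomagnesium dipentylcuprate F3. This adds syn across acetylene to give bromomagnesium bis[(1Z)-hept-1-enyl]cuprate F4. This monovalent copper reagent should open epoxide 5 at its CH2 carbon (THF, −30 °C, BF3·OEt2 if needed; H2O quench) to give 9 directly, with the Z geometry fixed by the syn carbometalation.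

**Step 1.** What may go wrong: double opening of the bis-epoxide, halide opening by magnesium salts, or lack of supply of enantiopure 2. The fallback sets out from 1 (used as Grignard reagent 3) and returns at 4; it replaces statistical mono-opening by desymmetrisation of a protected threitol. Purchasable (4R,5R)-2,2-dimethyl-1,3-dioxolane-4,5-dimethanol F5 would be monotosylated (TsCl, Ag2O, KI (cat.), CH2Cl2) to [(4R,5R)-5-(hydroxymethyl)-2,2-dimethyl-1,3-dioxolan-4-yl]methyl 4-methylbenzenesulfonate F6. Copper-catalysed coupling with excess 3 (Li2CuCl4 (cat.), THF, −20 °C to rt; H2O quench) should give [(4R,5R)-2,2-dimethyl-5-(non-8-en-1-yl)-1,3-dioxolan-4-yl]methanol F7. Tosylation (TsCl, pyridine) gives [(4R,5R)-2,2-dimethyl-5-(non-8-en-1-yl)-1,3-dioxolan-4-yl]methyl 4-methylbenzenesulfonate F8. Acetonide hydrolysis (aq HCl, MeOH) gives (2R,3R)-2,3-dihydroxydodec-11-en-1-yl 4-methylbenzenesulfonate F9. Brief treatment with K2CO3 in MeOH at 0 °C closes the C9 alkoxide onto the primary tosylate to give epoxy alcohol 4; the C10 hydroxyl could only form an oxetane and stays free.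

Further compounds
F1 | step 5 | tert-butyl (6Z,9R,10R)-10-{[tert-butyl(dimethyl)silyl]oxy}nonadeca-6,18-dien-9-yl carbonate | C=CCCCCCCC[C@@H](O[Si](C)(C)C(C)(C)C)[C@H](OC(=O)OC(C)(C)C)C/C=C\CCCCC
F2 | step 5 | (4R,6S)-4-[(1R)-1-{[tert-butyl(dimethyl)silyl]oxy}dec-9-en-1-yl]-6-[(1S)-1-iodohexyl]-1,3-dioxan-2-one | C=CCCCCCCC[C@@H](O[Si](C)(C)C(C)(C)C)[C@H]1C[C@H](OC(=O)O1)[C@@H](I)CCCCC
F3 | step 4 | bromomagnesium dipentylcuprate | CCCCC[Cu-]CCCCC.[Mg+]Br
F4 | step 4 | bromomagnesium bis[(1Z)-hept-1-enyl]cuprate | CCCCC/C=C\[Cu-]/C=C\CCCCC.[Mg+]Br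
F5 | step 1 | (4R,5R)-2,2-dimethyl-1,3-dioxolane-4,5-dimethanol | OC[C@H]1OC(C)(C)O[C@@H]1CO
F6 | step 1 | [(4R,5R)-5-(hydroxymethyl)-2,2-dimethyl-1,3-dioxolan-4-yl]methyl 4-methylbenzenesulfonate | Cc1ccc(cc1)S(=O)(=O)OC[C@H]1OC(C)(C)O[C@@H]1CO
F7 | step 1 | [(4R,5R)-2,2-dimethyl-5-(non-8-en-1-yl)-1,3-dioxolan-4-yl]methanol | C=CCCCCCCC[C@H]1OC(C)(C)O[C@@H]1CO
F8 | step 1 | [(4R,5R)-2,2-dimethyl-5-(non-8-en-1-yl)-1,3-dioxolan-4-yl]methyl 4-methylbenzenesulfonate | C=CCCCCCCC[C@H]1OC(C)(C)O[C@@H]1COS(=O)(=O)c1ccc(C)cc1
F9 | step 1 | (2R,3R)-2,3-dihydroxydodec-11-en-1-yl 4-methylbenzenesulfonate | C=CCCCCCCC[C@@H](O)[C@H](O)COS(=O)(=O)c1ccc(C)cc1
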